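**Plan**
- Retrosynthetic cuts, in order: O–Si at C4; the C4a–C5 bond of the cyclohexenone (intramolecular Vilsmeier–Haack-type acylation of a cyclic enol ether by a tethered tertiary amide); C4–H (hydride); O1–C8a (oxa-Michael); C4–C4a (acetylide on a Weinreb amide); C2–H (hydrogenation of a β-keto ester).
- Forward: a C20 β-hydroxy acyl unit and a C6 alkynamide are joined to an ynone; the pyran ring closes first (6-endo-dig), the carbocycle second, in the key step.
- Enabling feature: the enol ether O1–C8a=C4a inside the dihydropyran ring. C4a is its nucleophilic β-carbon, and C8a carries the three-carbon tether (C8–C7–C6) ending in the amide carbon C5. Activating the amide therefore closes the six-membered ring and gives the vinylogous ester at its final oxidation level without touching C4–O.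
- Stereochemistry: C2 (S) from a Noyori hydrogenation with (S)-BINAP–Ru; C4 (R) from a substrate-controlled Luche reduction that places the hydroxyl cis to the heptadecyl group (1,3-induction from C2).
- Helpers: NMe2 (activating group, leaves as dimethylamine in the key step) and a TBS ether on O4 (removed in the last step).

Key step: step 9

Assumption: the SMILES is read as the (2S,4R) isomer, with heptadecyl at C2 and hydroxyl at C4 cis on the dihydropyran ring; chromene numbering (O1, C2, C3, C4, C4a, C5–C8, C8a) is used throughout.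

**Step 1**
Reactants: 1 octadecanoyl chloride; 2 Meldrum's acid (2,2-dimethyl-1,3-dioxane-4,6-dione)
Product: 4 methyl 3-oxoicosanoate, via acyl Meldrum's acid 3 (not isolated)
Conditions: pyridine, CH2Cl2, 0 °C → rt; then MeOH, reflux
Reagents that add atoms: methanol, CO
Why: C-acylation of Meldrum's acid by the acid chloride followed by methanolysis of the acyl Meldrum's acid (loss of acetone and CO2) is the standard two-stage β-keto ester synthesis and creates no stereocenter.

**Step 2**
Reactants: 4 methyl 3-oxoicosanoate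
Product: 5 methyl (S)-3-hydroxyicosanoate
Conditions: H2 (50 bar), RuCl2[(S)-BINAP] (cat.), MeOH, 50 °C
Reagents that add atoms: none
Why: Noyori asymmetric hydrogenation, in which the β-keto ester chelates ruthenium and the (S)-BINAP ligand should direct hydride to the ketone face that gives the (S)-carbinol, the future C2 of the target.

**Step 3**
Reactants: 5 methyl (S)-3-hydroxyicosanoate
Product: 6 (S)-3-hydroxy-N-methoxy-N-methylicosanamide
Conditions: MeNH(OMe)·HCl, i-PrMgCl, THF, −20 → 0 °C
Reagents that add atoms: N,O-dimethylhydroxylamine hydrochloride, CNOC.Cl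
Why: Weinreb amide formation by aminolysis of the ester with the magnesium amide of N,O-dimethylhydroxylamine, which tolerates the free β-hydroxyl as its alkoxide and does not touch the carbinol stereocenter.

**Step 4**
Reactants: 7 hex-5-ynoic acid
Product: 9 N,N-dimethylhex-5-ynamide, via hex-5-ynoyl chloride 8 (not isolated)
Conditions: (COCl)2, cat. DMF, CH2Cl2, 0 °C → rt; then Me2NH (2 M in THF, excess), 0 °C
Reagents that add atoms: dimethylamine, CNC
Why: acid chloride formation and aminolysis (amide synthesis) install the tertiary amide that later serves as the latent acyl electrophile, the terminal alkyne being inert to both stages.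

**Step 5**
Reactants: 6 (S)-3-hydroxy-N-methoxy-N-methylicosanamide; 9 N,N-dimethylhex-5-ynamide
Product: 11 (9S)-9-hydroxy-N,N-dimethyl-7-oxohexacos-5-ynamide, via lithium acetylide 10 (not isolated)
Conditions: 9 (3.3 equiv), LDA (3.0 equiv), THF, −78 °C; then 6, −78 → −20 °C; cold aq. NaHSO4 quench
Reagents that add atoms: none
Why: Weinreb ketone synthesis, in which the alkyne C–H is several pK units more acidic than the amide α-C–H so the non-nucleophilic base should give acetylide 10 cleanly, one equivalent deprotonates the hydroxyl of 6 and the next adds once to the N-methoxy-N-methylamide (stable chelate, no over-addition), leaving the stereocenter untouched.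

**Step 6**
Reactants: 11 (9S)-9-hydroxy-N,N-dimethyl-7-oxohexacos-5-ynamide
Product: 12 4-[(2S)-2-heptadecyl-4-oxo-3,4-dihydro-2H-pyran-6-yl]-N,N-dimethylbutanamide
Conditions: AgOTf (10 mol %), CH2Cl2, rt, dark
Reagents that add atoms: none
Why: silver(I)-catalysed 6-endo-dig oxa-Michael cycloisomerisation, in which the ynone polarisation directs the hydroxyl oxygen to the β-alkyne carbon and, since the C–O bond of the carbinol is not broken, the (S) centre becomes C2 of the dihydropyranone unchanged.

**Step 7**
Reactants: 12 4-[(2S)-2-heptadecyl-4-oxo-3,4-dihydro-2H-pyran-6-yl]-N,N-dimethylbutanamide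
Product: 13 4-[(2S,4R)-2-heptadecyl-4-hydroxy-3,4-dihydro-2H-pyran-6-yl]-N,N-dimethylbutanamide
Conditions: NaBH4, CeCl3·7H2O, MeOH–THF (1:1), −40 °C; aq. NaHCO3 work-up
Reagents that add atoms: none
Why: Luche 1,2-reduction, in which the heptadecyl group sits pseudo-equatorial on the half-chair and hydride should add axially to C4 to give the pseudo-equatorial hydroxyl cis to the C2 substituent (4R, 1,3-induction), while CeCl3 suppresses conjugate reduction and the amide is inert.

**Step 8**
Reactants: 13 4-[(2S,4R)-2-heptadecyl-4-hydroxy-3,4-dihydro-2H-pyran-6-yl]-N,N-dimethylbutanamide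
Product: 14 4-[(2S,4R)-4-[(tert-butyldimethylsilyl)oxy]-2-heptadecyl-3,4-dihydro-2H-pyran-6-yl]-N,N-dimethylbutanamide
Conditions: TBSCl, imidazole, DMF, rt
Reagents that add atoms: tert-butyldimethylsilyl chloride, CC(C)(C)[Si](C)(C)Cl
Why: standard silylation of a secondary allylic alcohol under mildly basic conditions, which avoid Ferrier-type ionisation of the 4-hydroxy enol ether and mask the hydroxyl against triflic anhydride without affecting a stereocenter.

**Step 9**
Reactants: 14 4-[(2S,4R)-4-[(tert-butyldimethylsilyl)oxy]-2-heptadecyl-3,4-dihydro-2H-pyran-6-yl]-N,N-dimethylbutanamide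
Product: 17 (2S,4R)-4-[(tert-butyldimethylsilyl)oxy]-2-heptadecyl-2,3,4,6,7,8-hexahydro-5H-chromen-5-one, via O-triflyl iminium triflate 15 (not isolated), via cyclic vinylogous iminium triflate 16 (not isolated)
Conditions: Tf2O (1.1 equiv), 2,6-di-tert-butyl-4-methylpyridine (2.5 equiv), CH2Cl2 (0.02 M), −78 → 0 °C; then aq. NaOAc/AcOH buffer (pH ca. 5)–THF, rt
Reagents that add atoms: water, O
Why: Tf2O O-triflates the tertiary amide to the O-triflyl iminium ion 15 (or the keteniminium ion derived from it), whose carbon (future C5) is attacked by the β-carbon of the cyclic enol ether (future C4a); loss of triflate and of the C4a proton gives the vinylogous iminium 16, and buffered water then exchanges NMe2 for O to release the vinylogous ester. The closest known reaction type is the Vilsmeier–Haack C-acylation of enol ethers (C2-formylation of glycals) in its intramolecular form with a Tf2O-activated amide. The cyclohexenone ring closes in the 6-(enolendo)-exo mode, the three-carbon tether on C8a placing the iminium carbon over C4a. No stereocenter is created; C2 and C4 are spectators and keep their configuration. The step needs C–C bonding at C4a and not at C8a (spiro five-ring closure), which the polarisation of the O1–C8a=C4a enol ether secures, and activation of the amide in the presence of the allylic silyl ether, which the higher nucleophilicity of the amide oxygen, the low temperature, the hindered base (no free TfOH, hence no Ferrier ionisation at C4) and high dilution should secure. Hydrolysis at pH about 5 keeps the released dimethylamine protonated so that it cannot open the pyran by conjugate exchange.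

**Step 10**
Reactants: 17 (2S,4R)-4-[(tert-butyldimethylsilyl)oxy]-2-heptadecyl-2,3,4,6,7,8-hexahydro-5H-chromen-5-one
Product: 18 (2S,4R)-2-heptadecyl-4-hydroxy-2,3,4,6,7,8-hexahydro-5H-chromen-5-one
Conditions: TBAF, AcOH (1:1), THF, 0 °C → rt
Reagents that add atoms: none
Why: fluoride-mediated desilylation driven by Si–F bond formation, buffered with acetic acid so that neither acid-promoted loss of the allylic C4 oxygen nor base-promoted reaction of the vinylogous ester should intervene, both stereocenters being untouched.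

**Compound list**
1 | octadecanoyl chloride | CCCCCCCCCCCCCCCCCC(=O)Cl | starting material
2 | Meldrum's acid (2,2-dimethyl-1,3-dioxane-4,6-dione) | CC1(C)OC(=O)CC(=O)O1 | starting material
3 | 5-(1-hydroxyoctadecylidene)-2,2-dimethyl-1,3-dioxane-4,6-dione (acyl Meldrum's acid) | CCCCCCCCCCCCCCCCCC(O)=C1C(=O)OC(C)(C)OC1=O | intermediate (not isolated)
4 | methyl 3-oxoicosanoate | CCCCCCCCCCCCCCCCCC(=O)CC(=O)OC | intermediate
5 | methyl (S)-3-hydroxyicosanoate | CCCCCCCCCCCCCCCCC[C@H](O)CC(=O)OC | intermediate
6 | (S)-3-hydroxy-N-methoxy-N-methylicosanamide | CCCCCCCCCCCCCCCCC[C@H](O)CC(=O)N(C)OC | intermediate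
7 | hex-5-ynoic acid | C#CCCCC(=O)O | starting material
8 | hex-5-ynoyl chloride | C#CCCCC(=O)Cl | intermediate (not isolated)
9 | N,N-dimethylhex-5-ynamide | C#CCCCC(=O)N(C)C | intermediate
10 | lithium acetylide of 9 (lithium 6-(dimethylamino)-6-oxohex-1-yn-1-ide) | [Li]C#CCCCC(=O)N(C)C | intermediate (not isolated)
11 | (9S)-9-hydroxy-N,N-dimethyl-7-oxohexacos-5-ynamide | CCCCCCCCCCCCCCCCC[C@H](O)CC(=O)C#CCCCC(=O)N(C)C | intermediate
12 | 4-[(2S)-2-heptadecyl-4-oxo-3,4-dihydro-2H-pyran-6-yl]-N,N-dimethylbutanamide | CCCCCCCCCCCCCCCCC[C@H]1CC(=O)C=C(CCCC(=O)N(C)C)O1 | intermediate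
13 | 4-[(2S,4R)-2-heptadecyl-4-hydroxy-3,4-dihydro-2H-pyran-6-yl]-N,N-dimethylbutanamide | CCCCCCCCCCCCCCCCC[C@H]1C[C@@H](O)C=C(CCCC(=O)N(C)C)O1 | intermediate
14 | 4-[(2S,4R)-4-[(tert-butyldimethylsilyl)oxy]-2-heptadecyl-3,4-dihydro-2H-pyran-6-yl]-N,N-dimethylbutanamide | CCCCCCCCCCCCCCCCC[C@H]1C[C@@H](O[Si](C)(C)C(C)(C)C)C=C(CCCC(=O)N(C)C)O1 | intermediate
15 | O-triflyl iminium triflate of 14 | CCCCCCCCCCCCCCCCC[C@H]1C[C@@H](O[Si](C)(C)C(C)(C)C)C=C(CCCC(OS(=O)(=O)C(F)(F)F)=[N+](C)C)O1.[O-]S(=O)(=O)C(F)(F)F | intermediate (not isolated)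
16 | N-[(2S,4R)-4-[(tert-butyldimethylsilyl)oxy]-2-heptadecyl-2,3,4,6,7,8-hexahydro-5H-chromen-5-ylidene]-N-methylmethanaminium triflate | CCCCCCCCCCCCCCCCC[C@H]1C[C@@H](O[Si](C)(C)C(C)(C)C)C2=C(CCCC2=[N+](C)C)O1.[O-]S(=O)(=O)C(F)(F)F | intermediate (not isolated)
17 | (2S,4R)-4-[(tert-butyldimethylsilyl)oxy]-2-heptadecyl-2,3,4,6,7,8-hexahydro-5H-chromen-5-one | CCCCCCCCCCCCCCCCC[C@H]1C[C@@H](O[Si](C)(C)C(C)(C)C)C2=C(CCCC2=O)O1 | intermediate
18 | (2S,4R)-2-heptadecyl-4-hydroxy-2,3,4,6,7,8-hexahydro-5H-chromen-5-one | CCCCCCCCCCCCCCCCC[C@H]1C[C@@H](O)C2=C(CCCC2=O)O1 | target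

**Step count and risks**

Total steps: 10. Longest linear sequence: 9 (steps 1, 2, 3, 5, 6, 7, 8, 9, 10, from octadecanoyl chloride).

Steps most likely to fail:

1. Step 9. The activated amide may not be trapped fast enough by the enol ether, so that triflic anhydride attacks the enol ether carbon, adventitious acid ionises the allylic C4–O bond (Ferrier-type loss of the silyloxy group), or intermolecular oligomerisation takes over. During hydrolysis, amine exchange could open the pyran. The fallback is an anionic ring closure; it sets out from 12 and comes back at 17. α-Iodination of the vinylogous ester (I2, pyridine, CH2Cl2) should give 4-[(2S)-2-heptadecyl-5-iodo-4-oxo-3,4-dihydro-2H-pyran-6-yl]-N,N-dimethylbutanamide F1. Luche reduction should give the cis alcohol 4-[(2S,4R)-2-heptadecyl-4-hydroxy-5-iodo-3,4-dihydro-2H-pyran-6-yl]-N,N-dimethylbutanamide F2. Silylation (TBSCl, imidazole) should give 4-[(2S,4R)-4-[(tert-butyldimethylsilyl)oxy]-2-heptadecyl-5-iodo-3,4-dihydro-2H-pyran-6-yl]-N,N-dimethylbutanamide F3. Iodine–lithium exchange (t-BuLi, THF, −100 °C) and Parham cyclisation of the vinyllithium onto the dimethylamide, followed by aqueous work-up, should then give 17.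

2. Step 5. Partial enolisation of the amide in 9 may lead to self-condensation; addition to the alkoxide-bearing Weinreb amide may stall; and released N,O-dimethylhydroxylamine may add to the ynone during the quench. The fallback replaces the anionic coupling by a Pd/Cu-catalysed one; it sets out from 5 and comes back at 12. Silylation (TBSCl, imidazole) should give methyl (S)-3-[(tert-butyldimethylsilyl)oxy]icosanoate F4. Saponification (LiOH, THF–H2O) should give (S)-3-[(tert-butyldimethylsilyl)oxy]icosanoic acid F5. Oxalyl chloride with catalytic DMF should give (S)-3-[(tert-butyldimethylsilyl)oxy]icosanoyl chloride F6. Acyl Sonogashira coupling with 9 (PdCl2(PPh3)2, CuI, Et3N, THF, rt) should give (9S)-9-[(tert-butyldimethylsilyl)oxy]-N,N-dimethyl-7-oxohexacos-5-ynamide F7. TsOH·H2O in MeOH should then remove the silyl group and close the ring to 12.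

3. Step 10. The silyl ether at C4 is flanked by the C5 carbonyl and may cleave slowly; forcing conditions could cause acid- or base-induced loss of the C4 oxygen (dehydration towards the 2H-pyran dienone). The fallback changes the protecting-group plan from 13 onward and comes back at 18. Silylation with TESCl and imidazole should give 4-[(2S,4R)-2-heptadecyl-4-[(triethylsilyl)oxy]-3,4-dihydro-2H-pyran-6-yl]-N,N-dimethylbutanamide F8. Under the conditions of step 9 this should pass through its O-triflyl iminium triflate F9 and the cyclic vinylogous iminium triflate F10 to (2S,4R)-2-heptadecyl-4-[(triethylsilyl)oxy]-2,3,4,6,7,8-hexahydro-5H-chromen-5-one F11. Its much more labile silyl ether should be cleaved within minutes by HF·pyridine/pyridine in THF at −20 °C to give 18.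

**Further compounds**
F1 | step 9 | 4-[(2S)-2-heptadecyl-5-iodo-4-oxo-3,4-dihydro-2H-pyran-6-yl]-N,N-dimethylbutanamide | CCCCCCCCCCCCCCCCC[C@H]1CC(=O)C(I)=C(CCCC(=O)N(C)C)O1
F2 | step 9 | 4-[(2S,4R)-2-heptadecyl-4-hydroxy-5-iodo-3,4-dihydro-2H-pyran-6-yl]-N,N-dimethylbutanamide | CCCCCCCCCCCCCCCCC[C@H]1C[C@@H](O)C(I)=C(CCCC(=O)N(C)C)O1
F3 | step 9 | 4-[(2S,4R)-4-[(tert-butyldimethylsilyl)oxy]-2-heptadecyl-5-iodo-3,4-dihydro-2H-pyran-6-yl]-N,N-dimethylbutanamide | CCCCCCCCCCCCCCCCC[C@H]1C[C@@H](O[Si](C)(C)C(C)(C)C)C(I)=C(CCCC(=O)N(C)C)O1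
F4 | step 5 | methyl (S)-3-[(tert-butyldimethylsilyl)oxy]icosanoate | CCCCCCCCCCCCCCCCC[C@H](O[Si](C)(C)C(C)(C)C)CC(=O)OC
F5 | step 5 | (S)-3-[(tert-butyldimethylsilyl)oxy]icosanoic acid | CCCCCCCCCCCCCCCCC[C@H](O[Si](C)(C)C(C)(C)C)CC(=O)O
F6 | step 5 | (S)-3-[(tert-butyldimethylsilyl)oxy]icosanoyl chloride | CCCCCCCCCCCCCCCCC[C@H](O[Si](C)(C)C(C)(C)C)CC(=O)Cl
F7 | step 5 | (9S)-9-[(tert-butyldimethylsilyl)oxy]-N,N-dimethyl-7-oxohexacos-5-ynamide | CCCCCCCCCCCCCCCCC[C@H](O[Si](C)(C)C(C)(C)C)CC(=O)C#CCCCC(=O)N(C)C
F8 | step 10 | 4-[(2S,4R)-2-heptadecyl-4-[(triethylsilyl)oxy]-3,4-dihydro-2H-pyran-6-yl]-N,N-dimethylbutanamide | CCCCCCCCCCCCCCCCC[C@H]1C[C@@H](O[Si](CC)(CC)CC)C=C(CCCC(=O)N(C)C)O1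
F9 | step 10 | O-triflyl iminium triflate of F8 | CCCCCCCCCCCCCCCCC[C@H]1C[C@@H](O[Si](CC)(CC)CC)C=C(CCCC(OS(=O)(=O)C(F)(F)F)=[N+](C)C)O1.[O-]S(=O)(=O)C(F)(F)F
F10 | step 10 | N-[(2S,4R)-2-heptadecyl-4-[(triethylsilyl)oxy]-2,3,4,6,7,8-hexahydro-5H-chromen-5-ylidene]-N-methylmethanaminium triflate | CCCCCCCCCCCCCCCCC[C@H]1C[C@@H](O[Si](CC)(CC)CC)C2=C(CCCC2=[N+](C)C)O1.[O-]S(=O)(=O)C(F)(F)F
F11 | step 10 | (2S,4R)-2-heptadecyl-4-[(triethylsilyl)oxy]-2,3,4,6,7,8-hexahydro-5H-chromen-5-one | CCCCCCCCCCCCCCCCC[C@H]1C[C@@H](O[Si](CC)(CC)CC)C2=C(CCCC2=O)O1
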